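## Analysis of the target

The target is a single cyclohexane ring which, numbered as in quinic acid, carries a tertiary hydroxyl and the carboxylic acid on C1, methylenes at C2 and C6, the only free secondary hydroxyl on C3, and (E)-4-hydroxycinnamoyl esters on the oxygens of C4 and C5. Of its four stereocentres, O1, O3 and O4 lie on one face of the ring and O5 and the carboxyl group on the other, so the 1,3-diol is cis, C3/C4 is cis and C4/C5 is trans. The two aryl-conjugated enoate esters are the sensitive part: base or nucleophiles cleave them, they migrate to a neighbouring free hydroxyl (4 to 3) above neutral pH, hydrogenation would saturate them, and the phenols are easily oxidised. The last steps therefore have to be non-basic and non-reductive, and O3 has to stay distinguishable from O4 and O5 from the moment these oxygens exist. The difficulty is a quaternary carbinol stereocentre plus three secondary C–O centres that differ only in position and face. The feature used here is that the C4–C5 bond lies across the ring from C1. Written as a C4=C5 alkene next to a C3 carbonyl, the ring is a cyclohexenone that opens at that alkene to an acyclic α-hydroxy ester whose only stereocentre is C1, and that carbinol is the aldol retron of an α-keto ester.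

## Retrosynthetic reasoning

Target 20 back to diester 18 (through acid 19). Only protecting groups are removed: three silyl ethers (O3 and both phenols) and a tert-butyl ester. These were chosen because fluoride and anhydrous acid take them off, so no base or hydrogen touches the cinnamoyl esters. The forward steps must free O3 last, so that the 4-acyl group has little chance to move to it.

Diester 18 back to hydroxy ester 17 and acid 15. The acyl C–O bond at O4 is cut. In 17 the only acylable hydroxyl is O4 (O1 is tertiary, O3 is silylated), so a plain carbodiimide esterification is enough. A 5-to-4 acyl shift in 17 is harmless because both acyl groups are the same.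

Hydroxy ester 17 back to epoxide 12 and acid 15. The C5–O bond is cut. Letting the carboxylate of 15 open a C4–C5 epoxide brings O5 in already acylated, sets the 4,5-trans relation by inversion at C5, and unmasks O4 alone. The forward step must attack C5 and not C4.

Epoxide 12 back to cis-diol 10 (through epoxy diol 11). The silyl ether on O3 and the C4–O/C5–O bonds of the oxirane are removed. In 10 the allylic 3-OH and the homoallylic 1-OH lie on the same face, so a peracid is guided to that face and O4 ends up cis to O3. Silylation after epoxidation marks O3, the only secondary hydroxyl present.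

Cis-diol 10 back to enone 8. The C3–H bond is cut. A chelate from O1 to the C3 carbonyl oxygen would be a bridged bicycle with a bridgehead C=O, so chelate-controlled delivery cannot be relied on in this ring. Hydride delivered internally from a borohydride bound at O1 reaches C3 easily, but from the hydroxyl face, and gives the wrong epimer. C3 is therefore set by reagent control with a chiral oxazaborolidine and a borane that cannot be delivered from O1.

Enone 8 back to diene 7. This is the central cut, through the C4=C5 double bond. It is placed there because it leaves an acyclic precursor with one stereocentre, marks C3 as a carbonyl, and leaves C4/C5 as an alkene for later oxygenation. The forward ring-closing metathesis sets no stereocentre and only has to beat intermolecular metathesis.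

Diene 7 back to keto ester 4 and silyloxydiene 5. The C1–C2 bond is cut as an aldol bond. The tertiary carbinol next to an ester comes from face-selective addition of the enol silane of a vinyl ketone to the chelating α-keto ester under a chiral copper Lewis acid. This single catalytic step sets C1.

Keto ester 4 back to oxalate 1 and Grignard reagent 2. The bond between the ketone carbon and the allyl CH2 is cut. Mono-addition to the diester gives the keto ester in one step and brings in the tert-butyl ester used to the end.

Acid 15 back to p-coumaric acid 13. Only the phenol silyl ether is removed; the coumaroyl unit is bought with its E double bond in place.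

## Alternatives that were turned down

Alternative 1: The C1–O bond is disconnected, which leads back to a shikimate enoate whose 4,5-diol is tied up as a butane-2,3-diacetal, methyl 4,5-O-(2,3-dimethoxybutane-2,3-diyl)shikimate A2. In the forward step the free allylic 3-hydroxyl of A2 steers a nucleophilic alkyl hydroperoxide salt, or a strong peracid, to its own face of the C1=C2 enoate. The product is the 1,2-epoxide cis to the 3-OH, methyl 1,2-anhydro-4,5-O-(2,3-dimethoxybutane-2,3-diyl)-2-hydroxyquinate A1.
- For it: C3, C4 and C5 come from the chiral pool, and the C1–O bond is placed on the correct face by a short-range directing effect.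
- Against it: A1 carries an oxygen at C2 that the target lacks. The oxirane must be cleaved reductively at C2–O while the C1–O bond is kept, and the C1–O bond, α to the ester, is the one electron-transfer reductants break first. That costs at least a halide opening and a dehalogenation.
- Against it: once the C2 oxygen of A1 is gone, what remains is a 4,5-protected quinate ester that (−)-quinic acid A3 gives directly by esterification and acetalisation, so the sequence is a detour.
- Against it: the protection is the inverse of what is needed (O4 and O5 masked, O3 free), and the methyl ester cannot be removed at the end without hydrolysis that the cinnamoyl esters do not survive.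
- Comparison: Alternative 1 is more secure at C3–C5. The chosen route offers instead oxygens that arrive already differentiated, an acid-labile ester, and no dependence on the pool.

Alternative 2: The C1–C2 and C1–C6 bonds are disconnected in a five-plus-one ring construction. The diiodide 2,3,4-tri-O-benzyl-1,5-dideoxy-1,5-diiodo-D-arabinitol A5 supplies ring carbons C2 to C6, and 2-lithio-1,3-dithiane A6, lithiated again after the first substitution, supplies C1. Two successive displacements of iodide close the cyclohexane as the spiro dithioketal (8R,10R)-8,9,10-tris(benzyloxy)-1,5-dithiaspiro[5.5]undecane A4.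
- For it: the C3–C5 triad is fixed by the pentitol and the ring closure is a simple double SN2 reaction.
- Against it: both C–I carbons of A5 are primary but slowed by a β-benzyloxy group, and after the first alkylation of A6 the second needs a hindered 2-alkyl dithiane anion.
- Against it: A4 has neither the carboxyl carbon nor the C1 stereocentre. After unmasking the ketone, a one-carbon nucleophile must add with facial control from remote benzyloxy groups only.
- Against it: the three oxygens of A4 carry identical benzyl ethers. These must be removed by hydrogenolysis before any cinnamoyl group is present, which returns a polyol with the same differentiation problem as A3, after more than a dozen steps.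
- Comparison: Alternative 2 is at least as strong on C3–C5. The chosen route controls C1 first, by catalysis, and never has to tell three equal ethers apart.

Alternative 3: The two acyl C–O bonds and the two acyl C–Cα bonds are disconnected together. The diol p-methoxybenzyl 3-O-(tert-butyldimethylsilyl)quinate A8, made from A3, is combined with two molecules of carbon monoxide A10 and two molecules of (E)-tert-butyl[4-(2-iodovinyl)phenoxy]dimethylsilane A9 under a palladium catalyst with a wide-bite-angle bisphosphine and an amine base. The product is p-methoxybenzyl 3-O-(tert-butyldimethylsilyl)-4,5-bis-O-[(E)-4-(tert-butyldimethylsilyloxy)cinnamoyl]quinate A7.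
- For it: all four ring stereocentres are bought, and the protecting groups of A7 come off with acid and fluoride.
- Against it: the acyl-palladium intermediate must be trapped by the two hindered secondary alcohols of A8 on neighbouring carbons. Such alcohols are slow partners, so Heck reaction of A9 with cinnamate already formed, uptake of a second molecule of A10 (double carbonylation) and stalling at the monoester compete.
- Against it: the vinyl iodide A9 takes more steps to make than the acid it replaces, which is sold. The carbonylation builds a bond that ordinary acylation of A8 gets for nothing.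
- Comparison: starting from A3 is shorter and stereochemically safer than the chosen route, and that is conceded. The chosen route offers a de novo ring open to either enantiomer by choice of ligand, to labels and to ring analogues, and it brings O5 in as the ester.

Key step: step 3

Remark: ring positions are numbered as in quinic acid throughout (C1 quaternary, C3 free hydroxyl, C4 and C5 acylated), and the (R,R) ligand of step 2 is assumed to induce the sense opposite to that known for its (S,S) enantiomer with pyruvate esters.

## Route

Step 1
Reactants: 1 di-tert-butyl oxalate; 2 allylmagnesium bromide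
Product: 4 tert-butyl 2-oxopent-4-enoate, via magnesium hemiketal alkoxide 3 (not isolated)
Conditions: 2 (1.0 equiv, Et2O) added to 1 (1.3 equiv), THF, −78 °C; 1 M HCl at −78 °C
Reagents that add atoms: none
Why: Mono-addition of a Grignard reagent to a dialkyl oxalate; the chelated tetrahedral adduct 3 persists at −78 °C and releases the ketone only on the cold quench, so the allyl nucleophile never meets 4, and inverse addition into excess hindered diester further suppresses double addition. Product 4 is used at once because the β,γ-unsaturated keto ester can drift into conjugation.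

Step 2
Reactants: 4 tert-butyl 2-oxopent-4-enoate; 5 2-(trimethylsilyloxy)buta-1,3-diene
Product: 7 tert-butyl (R)-2-allyl-2-hydroxy-4-oxohex-5-enoate, via O-trimethylsilyl aldol adduct 6 (not isolated)
Conditions: Cu(OTf)2 (10 mol%), (R,R)-t-Bu-box [2,2'-(propane-2,2-diyl)bis((4R)-4-tert-butyl-4,5-dihydrooxazole)] (11 mol%), 5 (1.5 equiv), THF, −78 °C; then 1 M HCl/THF, 0 °C, brief
Reagents that add atoms: none
Why: Catalytic enantioselective Mukaiyama aldol addition of a ketone enol silane to an α-keto ester: 4 chelates divalent copper through both carbonyl oxygens, one tert-butyl group of the ligand covers one face of the ketone, and the enol silane terminus of 5 adds to the other with silicon passing to the new alkoxide. With pyruvates the (S,S) ligand gives the (S)-carbinol (nucleophile arm ranked third, ketone alkyl fourth), so the (R,R) ligand should give (R)-7; brief cold acid cleaves the tertiary silyl ether.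

Step 3
Reactants: 7 tert-butyl (R)-2-allyl-2-hydroxy-4-oxohex-5-enoate
Product: 8 tert-butyl (R)-1-hydroxy-5-oxocyclohex-3-ene-1-carboxylate
Conditions: (H2IMes)(PCy3)Cl2Ru=CHPh (second-generation Grubbs catalyst, 5 mol%), CH2Cl2 (0.01 M), 40 °C
Reagents that add atoms: none
Why: Ring-closing olefin metathesis, the closest known type being closure of dienes that hold a vinyl ketone and a terminal alkene to cyclohex-2-enones with N-heterocyclic-carbene ruthenium benzylidenes. The catalyst exchanges its benzylidene with the electron-rich allyl terminus (C5), the chain-bound alkylidene adds across the vinyl ketone C=C (C4) to a ruthenacyclobutane, and cycloreversion releases the C4=C5 bond and, after turnover, ethene. The six-membered carbocycle is thus closed by intramolecular [2+2] cycloaddition and cycloreversion between the two chain ends, which places the new alkene in conjugation with the C3 carbonyl. No stereocentre is formed, and C1, a fully substituted carbon, cannot epimerise. The selectivity needed is ring closure over cross-metathesis to dimers: the quaternary C1 bends the two arms together (Thorpe–Ingold effect), six is the favoured ring size, the enone end does not readily homodimerise, and high dilution does the rest. The free tertiary hydroxyl and the ester are tolerated by this catalyst and loss of ethene drives the reaction. Neutral conditions and moderate temperature are kept so that the β-hydroxy enone does not dehydrate and aromatise.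

Step 4
Reactants: 8 tert-butyl (R)-1-hydroxy-5-oxocyclohex-3-ene-1-carboxylate
Product: 10 tert-butyl (1R,5R)-1,5-dihydroxycyclohex-3-ene-1-carboxylate, via secondary catecholborate ester 9 (not isolated)
Conditions: (S)-1-methyl-3,3-diphenyltetrahydro-1H,3H-pyrrolo[1,2-c][1,3,2]oxazaborole ((S)-Me-CBS, 0.5 equiv), catecholborane (2.0 equiv), toluene/CH2Cl2, −78 °C; then MeOH, pH 7 buffer
Reagents that add atoms: none
Why: Corey–Bakshi–Shibata reduction of a cyclic enone, which is held s-trans and is reduced 1,2; the alkene arm (C4) acts as the large group and the CH2 arm (C2) as the small one, so the (S)-catalyst should deliver hydride to the Si face of C3 and give the (R)-carbinol, the 3-OH cis to the 1-OH. Catecholborane is used because a borate formed at the tertiary hydroxyl carries no hydride and cannot deliver one to the wrong face.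

Step 5
Reactants: 10 tert-butyl (1R,5R)-1,5-dihydroxycyclohex-3-ene-1-carboxylate
Product: 11 tert-butyl (1S,3S,5R,6R)-3,5-dihydroxy-7-oxabicyclo[4.1.0]heptane-3-carboxylate
Conditions: mCPBA (1.3 equiv), NaHCO3, CH2Cl2, 0 °C to rt
Reagents that add atoms: 3-chloroperoxybenzoic acid (mCPBA), O=C(OO)c1cccc(Cl)c1
Why: Henbest hydroxyl-directed epoxidation: the allylic 3-OH and the homoallylic 1-OH lie on the same face and hydrogen-bond to the peracid, so oxygen is delivered to that face and the C4–O bond ends up cis to the 3-OH. The bicarbonate buffer keeps the acid by-product from opening the oxirane.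

Step 6
Reactants: 11 tert-butyl (1S,3S,5R,6R)-3,5-dihydroxy-7-oxabicyclo[4.1.0]heptane-3-carboxylate
Product: 12 tert-butyl (1S,3R,5R,6S)-5-[(tert-butyldimethylsilyl)oxy]-3-hydroxy-7-oxabicyclo[4.1.0]heptane-3-carboxylate
Conditions: t-BuMe2SiCl (1.2 equiv), imidazole (2.5 equiv), DMF, 0 °C to rt
Reagents that add atoms: tert-butyldimethylsilyl chloride, CC(C)(C)[Si](C)(C)Cl
Why: Silylation of a secondary alcohol beside a tertiary one under Corey conditions; the tertiary α-hydroxy ester does not react with the silyl chloride, and imidazole leaves the oxirane and the ester alone. The silyl ether marks O3 as the oxygen that stays free at the end.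

Step 7
Reactants: 13 p-coumaric acid
Product: 15 (E)-3-[4-(triisopropylsilyloxy)phenyl]prop-2-enoic acid, via bis-silylated coumarate 14 (not isolated)
Conditions: i-Pr3SiCl (2.3 equiv), imidazole (5 equiv), DMF, rt; then K2CO3 (1.1 equiv), MeOH/THF/H2O, 0 °C; 1 M HCl to pH 3
Reagents that add atoms: triisopropylsilyl chloride, CC(C)[Si](Cl)(C(C)C)C(C)C
Why: Silylation of both the phenol and the acid, then selective hydrolysis of the much more labile silyl ester. The hindered aryl triisopropylsilyl ether resists brief carbonate treatment and is chosen over smaller silyl groups so that it survives the warm carboxylate medium of step 8.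

Step 8
Reactants: 12 tert-butyl (1S,3R,5R,6S)-5-[(tert-butyldimethylsilyl)oxy]-3-hydroxy-7-oxabicyclo[4.1.0]heptane-3-carboxylate; 15 (E)-3-[4-(triisopropylsilyloxy)phenyl]prop-2-enoic acid
Product: 17 tert-butyl 3-O-(tert-butyldimethylsilyl)-5-O-[(E)-3-(4-triisopropylsilyloxyphenyl)prop-2-enoyl]quinate, via caesium carboxylate 16 (not isolated)
Conditions: 15 (2.5 equiv), Cs2CO3 (0.3 equiv), DMF, 80 °C
Reagents that add atoms: none
Why: SN2 opening of an epoxide by a carboxylate with the free acid as proton source: attack at C5 from the face opposite the oxirane oxygen inverts C5 and leaves the C4–O bond untouched, which gives the 4,5-trans arrangement directly as the ester. C5 should be preferred because C4 is deactivated by the adjacent C3–O bond and flanked by the silyl ether, and because the C5 pathway runs through the half-chair with the 3-silyloxy and 1-hydroxyl groups pseudo-equatorial (trans-diaxial opening). The excess acid protonates the C4 alkoxide at once, so the silyl group should not move from O3 to O4.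

Step 9
Reactants: 17 tert-butyl 3-O-(tert-butyldimethylsilyl)-5-O-[(E)-3-(4-triisopropylsilyloxyphenyl)prop-2-enoyl]quinate; 15 (E)-3-[4-(triisopropylsilyloxy)phenyl]prop-2-enoic acid
Product: 18 tert-butyl 3-O-(tert-butyldimethylsilyl)-4,5-bis-O-[(E)-3-(4-triisopropylsilyloxyphenyl)prop-2-enoyl]quinate
Conditions: 15 (1.5 equiv), N,N'-diisopropylcarbodiimide (1.6 equiv), 4-(dimethylamino)pyridine (0.3 equiv), CH2Cl2, 0 °C to rt
Reagents that add atoms: none
Why: Steglich esterification of the only remaining secondary alcohol; the tertiary 1-OH is not acylated under these conditions. A 5-to-4 acyl shift beforehand would be harmless because both acyl groups are the same.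

Step 10
Reactants: 18 tert-butyl 3-O-(tert-butyldimethylsilyl)-4,5-bis-O-[(E)-3-(4-triisopropylsilyloxyphenyl)prop-2-enoyl]quinate
Product: 19 3-O-(tert-butyldimethylsilyl)-4,5-bis-O-[(E)-3-(4-triisopropylsilyloxyphenyl)prop-2-enoyl]quinic acid
Conditions: CF3CO2H/CH2Cl2 (1:4), 0 °C to rt
Reagents that add atoms: none
Why: Acidolysis of the tert-butyl ester with loss of 2-methylpropene; the cinnamoyl esters and aryl silyl ethers are stable to anhydrous acid for this time, and no base is present to cleave or shift an ester. Partial loss of the 3-O-silyl group would not matter because the next step removes it.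

Step 11
Reactants: 19 3-O-(tert-butyldimethylsilyl)-4,5-bis-O-[(E)-3-(4-triisopropylsilyloxyphenyl)prop-2-enoyl]quinic acid
Product: 20 target
Conditions: HF·pyridine (excess), THF/pyridine, 0 °C to rt; acidic work-up, reverse-phase chromatography
Reagents that add atoms: none
Why: Fluoride-mediated cleavage of the two aryl silyl ethers and the one alkyl silyl ether under weakly acidic conditions, which frees the phenols and the 3-OH without touching the esters; the hindered aryl ethers are the slowest to go, so excess reagent and an extended reaction time are planned. Acidic work-up keeps the 4-acyl group from moving to O3.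

## Compound list

1 | di-tert-butyl oxalate | CC(C)(C)OC(=O)C(=O)OC(C)(C)C | starting material
2 | allylmagnesium bromide | C=CC[Mg]Br | starting material
3 | bromomagnesium alkoxide of tert-butyl 2-tert-butoxy-2-hydroxypent-4-enoate (tetrahedral adduct, racemic) | C=CCC(O[Mg]Br)(OC(C)(C)C)C(=O)OC(C)(C)C | intermediate (not isolated)
4 | tert-butyl 2-oxopent-4-enoate | C=CCC(=O)C(=O)OC(C)(C)C | intermediate
5 | 2-(trimethylsilyloxy)buta-1,3-diene | C=CC(=C)O[Si](C)(C)C | starting material
6 | tert-butyl (R)-2-allyl-4-oxo-2-(trimethylsilyloxy)hex-5-enoate | C=CC(=O)C[C@@](O[Si](C)(C)C)(C(=O)OC(C)(C)C)CC=C | intermediate (not isolated)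
7 | tert-butyl (R)-2-allyl-2-hydroxy-4-oxohex-5-enoate | C=CC(=O)C[C@@](O)(C(=O)OC(C)(C)C)CC=C | intermediate
8 | tert-butyl (R)-1-hydroxy-5-oxocyclohex-3-ene-1-carboxylate | O=C1C=CC[C@](O)(C(=O)OC(C)(C)C)C1 | intermediate
9 | tert-butyl (1R,5R)-5-(1,3,2-benzodioxaborol-2-yloxy)-1-hydroxycyclohex-3-ene-1-carboxylate | c1ccc2OB(Oc2c1)O[C@H]1C=CC[C@](O)(C(=O)OC(C)(C)C)C1 | intermediate (not isolated)
10 | tert-butyl (1R,5R)-1,5-dihydroxycyclohex-3-ene-1-carboxylate | O[C@H]1C=CC[C@](O)(C(=O)OC(C)(C)C)C1 | intermediate
11 | tert-butyl (1S,3S,5R,6R)-3,5-dihydroxy-7-oxabicyclo[4.1.0]heptane-3-carboxylate | O[C@H]1[C@H]2O[C@H]2C[C@](O)(C(=O)OC(C)(C)C)C1 | intermediate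
12 | tert-butyl (1S,3R,5R,6S)-5-[(tert-butyldimethylsilyl)oxy]-3-hydroxy-7-oxabicyclo[4.1.0]heptane-3-carboxylate | CC(C)(C)[Si](C)(C)O[C@H]1[C@H]2O[C@H]2C[C@](O)(C(=O)OC(C)(C)C)C1 | intermediate
13 | p-coumaric acid | OC(=O)/C=C/c1ccc(O)cc1 | starting material
14 | triisopropylsilyl (E)-3-[4-(triisopropylsilyloxy)phenyl]prop-2-enoate | CC(C)[Si](C(C)C)(C(C)C)OC(=O)/C=C/c1ccc(O[Si](C(C)C)(C(C)C)C(C)C)cc1 | intermediate (not isolated)
15 | (E)-3-[4-(triisopropylsilyloxy)phenyl]prop-2-enoic acid | OC(=O)/C=C/c1ccc(O[Si](C(C)C)(C(C)C)C(C)C)cc1 | intermediate
16 | caesium (E)-3-[4-(triisopropylsilyloxy)phenyl]prop-2-enoate | [Cs+].[O-]C(=O)/C=C/c1ccc(O[Si](C(C)C)(C(C)C)C(C)C)cc1 | intermediate (not isolated)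
17 | tert-butyl 3-O-(tert-butyldimethylsilyl)-5-O-[(E)-3-(4-triisopropylsilyloxyphenyl)prop-2-enoyl]quinate | O[C@@H]1[C@H](O[Si](C)(C)C(C)(C)C)C[C@@](O)(C(=O)OC(C)(C)C)C[C@H]1OC(=O)/C=C/c1ccc(O[Si](C(C)C)(C(C)C)C(C)C)cc1 | intermediate
18 | tert-butyl 3-O-(tert-butyldimethylsilyl)-4,5-bis-O-[(E)-3-(4-triisopropylsilyloxyphenyl)prop-2-enoyl]quinate | O=C(/C=C/c1ccc(O[Si](C(C)C)(C(C)C)C(C)C)cc1)O[C@@H]1[C@H](O[Si](C)(C)C(C)(C)C)C[C@@](O)(C(=O)OC(C)(C)C)C[C@H]1OC(=O)/C=C/c1ccc(O[Si](C(C)C)(C(C)C)C(C)C)cc1 | intermediate
19 | 3-O-(tert-butyldimethylsilyl)-4,5-bis-O-[(E)-3-(4-triisopropylsilyloxyphenyl)prop-2-enoyl]quinic acid | O=C(/C=C/c1ccc(O[Si](C(C)C)(C(C)C)C(C)C)cc1)O[C@@H]1[C@H](O[Si](C)(C)C(C)(C)C)C[C@@](O)(C(=O)O)C[C@H]1OC(=O)/C=C/c1ccc(O[Si](C(C)C)(C(C)C)C(C)C)cc1 | intermediate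
20 | target | O=C(/C=C/c1ccc(O)cc1)O[C@@H]1[C@H](O)C[C@@](O)(C(=O)O)C[C@H]1OC(=O)/C=C/c1ccc(O)cc1 | target

## Step count and least certain steps

Total: 11 steps. Longest linear sequence: 10 steps (steps 1 to 6 and 8 to 11, from 1 and 2 to 20); step 7 is a one-step side branch.

Step 3 (key step). The most likely failures are:
- slow turnover, because the alkylidene formed at the allyl end can be held by the ester carbonyl or the hydroxyl;
- cross-metathesis of the vinyl ketone between molecules;
- migration of the allyl double bond by ruthenium hydride species;
- dehydration and aromatisation of the β-hydroxy enone on long heating.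

The fallback sets out from 7 and returns at 8. Luche reduction (NaBH4, CeCl3·7H2O, MeOH, −40 °C) converts the vinyl ketone into tert-butyl (2R)-2-allyl-2,4-dihydroxyhex-5-enoate F1 as a pair of C4 epimers. This diene has two electron-rich terminal alkenes and should close with the same ruthenium catalyst to tert-butyl (1R)-1,5-dihydroxycyclohex-3-ene-1-carboxylate F2 (both C5 epimers, the cis one being 10). MnO2 in CH2Cl2 then oxidises the allylic alcohol of the mixture to 8.

Step 8. The most likely failures are:
- poor regioselectivity, since the trajectory to C5 passes an axial ester on C1 and attack at C4 would give the wrong configuration at both carbons;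
- silyl migration from O3 to O4 if the alkoxide is not protonated fast enough;
- loss of the aryl silyl ether by carboxylate attack at silicon.

The fallback sets out from 12 and returns at 18. BF3·OEt2 in CH2Cl2 at −40 °C activates the oxirane. The ester carbonyl oxygen, which sits on the face opposite the oxirane and can only reach C5 in a five-membered ring, closes onto C5 with loss of 2-methylpropene and gives 3-O-(tert-butyldimethylsilyl)quinic acid 1,5-lactone F3. LiOH in THF/H2O at 0 °C opens the strained lactone to 3-O-(tert-butyldimethylsilyl)quinic acid F4. O-tert-Butyl-N,N'-diisopropylisourea in CH2Cl2 restores the ester as tert-butyl 3-O-(tert-butyldimethylsilyl)quinate F5. Double Steglich acylation of its 4,5-diol with 15 (3 equiv, N,N'-diisopropylcarbodiimide, 4-(dimethylamino)pyridine) gives 18.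

Step 4. The most likely failure is poor facial selectivity. The CH2 arm carries a quaternary carbon and is not as small as in simple cyclohexenones, the ring's own bias may oppose the catalyst, and uncatalysed background reduction is unselective. The fallback sets out from 8 and returns at 10. Me4NBH(OAc)3 in MeCN/AcOH at −20 °C binds to the 1-OH and delivers hydride internally to the hydroxyl face of C3, which should give the trans-diol tert-butyl (1R,5S)-1,5-dihydroxycyclohex-3-ene-1-carboxylate F6. A Mitsunobu reaction (PPh3, diisopropyl azodicarboxylate, 4-nitrobenzoic acid, toluene, 0 °C) inverts the secondary allylic carbinol to tert-butyl (1R,5R)-1-hydroxy-5-(4-nitrobenzoyloxy)cyclohex-3-ene-1-carboxylate F7. K2CO3 in MeOH at 0 °C removes the nitrobenzoate and gives 10.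

Step 2. The most likely failures are:
- erosion of enantioselectivity with an allyl rather than a methyl ketone substituent and a tert-butyl ester;
- hetero-Diels–Alder addition of the diene across the activated ketone instead of aldol addition;
- acid-mediated conjugate addition to the vinyl ketone during desilylation.

The fallback sets out from 4 and returns at 7. With the same copper catalyst, 1-(ethylsulfanyl)-1-(trimethylsilyloxy)ethene, which is not a diene, adds to 4 to give tert-butyl (R)-2-[2-(ethylsulfanyl)-2-oxoethyl]-2-(trimethylsilyloxy)pent-4-enoate F8. 1 M HCl cleaves this to tert-butyl (R)-2-[2-(ethylsulfanyl)-2-oxoethyl]-2-hydroxypent-4-enoate F9. Liebeskind–Srogl coupling with tributyl(vinyl)stannane [Pd2(dba)3 (zerovalent palladium), tri(2-furyl)phosphine, Cu(O2PPh2) (monovalent copper), THF, 50 °C] converts the thioester into the vinyl ketone 7.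

## Further compounds

F1 | step 3 | tert-butyl (2R)-2-allyl-2,4-dihydroxyhex-5-enoate (C4 epimers) | C=CC(O)C[C@@](O)(C(=O)OC(C)(C)C)CC=C
F2 | step 3 | tert-butyl (1R)-1,5-dihydroxycyclohex-3-ene-1-carboxylate (C5 epimers) | OC1C=CC[C@](O)(C(=O)OC(C)(C)C)C1
F3 | step 8 | 3-O-(tert-butyldimethylsilyl)quinic acid 1,5-lactone | O[C@@H]1[C@H](O[Si](C)(C)C(C)(C)C)C[C@]2(O)C[C@H]1OC2=O
F4 | step 8 | 3-O-(tert-butyldimethylsilyl)quinic acid | O[C@@H]1[C@H](O[Si](C)(C)C(C)(C)C)C[C@@](O)(C(=O)O)C[C@H]1O
F5 | step 8 | tert-butyl 3-O-(tert-butyldimethylsilyl)quinate | O[C@@H]1[C@H](O[Si](C)(C)C(C)(C)C)C[C@@](O)(C(=O)OC(C)(C)C)C[C@H]1O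
F6 | step 4 | tert-butyl (1R,5S)-1,5-dihydroxycyclohex-3-ene-1-carboxylate | O[C@@H]1C=CC[C@](O)(C(=O)OC(C)(C)C)C1
F7 | step 4 | tert-butyl (1R,5R)-1-hydroxy-5-(4-nitrobenzoyloxy)cyclohex-3-ene-1-carboxylate | O=C(O[C@H]1C=CC[C@](O)(C(=O)OC(C)(C)C)C1)c1ccc(cc1)[N+](=O)[O-]
F8 | step 2 | tert-butyl (R)-2-[2-(ethylsulfanyl)-2-oxoethyl]-2-(trimethylsilyloxy)pent-4-enoate | CCSC(=O)C[C@@](O[Si](C)(C)C)(C(=O)OC(C)(C)C)CC=C
F9 | step 2 | tert-butyl (R)-2-[2-(ethylsulfanyl)-2-oxoethyl]-2-hydroxypent-4-enoate | CCSC(=O)C[C@@](O)(C(=O)OC(C)(C)C)CC=C
A1 | alternative 1 | methyl 1,2-anhydro-4,5-O-(2,3-dimethoxybutane-2,3-diyl)-2-hydroxyquinate | COC(=O)[C@]12O[C@H]1[C@@H](O)[C@H]3O[C@](C)(OC)[C@@](C)(OC)O[C@@H]3C2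
A2 | alternative 1 | methyl 4,5-O-(2,3-dimethoxybutane-2,3-diyl)shikimate | COC(=O)C1=C[C@@H](O)[C@H]2O[C@](C)(OC)[C@@](C)(OC)O[C@@H]2C1
A3 | alternative 1 | (−)-quinic acid | O[C@@H]1[C@H](O)C[C@@](O)(C(=O)O)C[C@H]1O
A4 | alternative 2 | (8R,10R)-8,9,10-tris(benzyloxy)-1,5-dithiaspiro[5.5]undecane | c1ccccc1COC1[C@H](OCc2ccccc2)CC2(SCCCS2)C[C@H]1OCc1ccccc1
A5 | alternative 2 | 2,3,4-tri-O-benzyl-1,5-dideoxy-1,5-diiodo-D-arabinitol | IC[C@@H](OCc1ccccc1)C(OCc1ccccc1)[C@H](OCc1ccccc1)CI
A6 | alternative 2 | 2-lithio-1,3-dithiane | [Li]C1SCCCS1
A7 | alternative 3 | p-methoxybenzyl 3-O-(tert-butyldimethylsilyl)-4,5-bis-O-[(E)-4-(tert-butyldimethylsilyloxy)cinnamoyl]quinate | O=C(/C=C/c1ccc(O[Si](C)(C)C(C)(C)C)cc1)O[C@@H]1[C@H](O[Si](C)(C)C(C)(C)C)C[C@@](O)(C(=O)OCc2ccc(OC)cc2)C[C@H]1OC(=O)/C=C/c1ccc(O[Si](C)(C)C(C)(C)C)cc1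
A8 | alternative 3 | p-methoxybenzyl 3-O-(tert-butyldimethylsilyl)quinate | O[C@@H]1[C@H](O[Si](C)(C)C(C)(C)C)C[C@@](O)(C(=O)OCc2ccc(OC)cc2)C[C@H]1O
A9 | alternative 3 | (E)-tert-butyl[4-(2-iodovinyl)phenoxy]dimethylsilane | I/C=C/c1ccc(O[Si](C)(C)C(C)(C)C)cc1
A10 | alternative 3 | carbon monoxide | [C-]#[O+]
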